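**Retrosynthetic overview**

1. The strategy rests on ring A: all six carbons are substituted, with oxygen on C5, C7, C8 and C8a, prenyl on C6 and the acyl carbon C4 on C4a, so this ring is built rather than bought.
2. Ring A comes from a benzannulation of 3-siloxy-4-methoxycyclobutenone 9 with ethoxyacetylene 10, which makes C4a–C8a and C5–C6 and re-forms C8–C8a. The product, phenol 15, has C7–O silylated, C5–O as an ethyl ether and only the C8a hydroxyl free.
3. Cyclobutenone 9 comes from the [2+2] addition of methoxyketene to prenyl siloxyalkyne 6, itself made from prenyl bromide through the skipped enyne and its ynolate.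
4. Ring C follows: the 2,4,5-trimethoxyphenylacetyl group (ring B, from acid 16) is moved onto C4a by a Fries rearrangement, and a one-carbon closure (C2) onto the lone C8a hydroxyl gives the pyranone.
5. The C5 oxygen is carried as an ethyl ether because ethoxyacetylene is a stable commercial ynol ether, whereas the parent siloxyacetylene would depend on an unsecured ynolate O-silylation. The ethyl group sits peri to the C4 carbonyl and is removed by chelation, the C7 silyl group by fluoride. Ring order: A (step 4), then C (step 7).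

Key step: step 4

Remark: 9 is made and used as the racemate; its one stereocentre becomes the aromatic carbon C8, and the target has no stereocentre.

**Route**

Step 1
Reactants: 1 prenyl bromide (1-bromo-3-methylbut-2-ene); 2 ethynylmagnesium bromide (HC≡CMgBr, THF solution)
Product: 3 5-methylhex-4-en-1-yne
Conditions: CuCl (5 mol %), THF, 0 °C → rt
Reagents that add atoms: none
Why: Copper-catalysed coupling of an alkynyl Grignard reagent with a primary allylic bromide is the standard route to skipped enynes, the copper acetylide displacing bromide at the unhindered CH2.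

Step 2
Reactants: 3 5-methylhex-4-en-1-yne
Product: 6 triisopropyl[(5-methylhex-4-en-1-yn-1-yl)oxy]silane, via lithium acetylide 4 (not isolated), via lithium ynolate 5 (not isolated)
Conditions: n-BuLi, THF, −78 °C; t-BuOOLi (from t-BuOOH and LiN(SiMe3)2), −78 → 0 °C; i-Pr3SiOTf, −78 → 0 °C
Reagents that add atoms: tert-butyl hydroperoxide (used as t-BuOOLi), CC(C)(C)OO; triisopropylsilyl trifluoromethanesulfonate, CC(C)[Si](OS(=O)(=O)C(F)(F)F)(C(C)C)C(C)C
Why: Oxidation of a lithium acetylide by lithium tert-butyl peroxide (attack of the acetylide carbon on peroxide oxygen) is a known ynolate synthesis, and a bulky silyl triflate silylates alkyl-substituted ynolates on oxygen to give isolable siloxyalkynes.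

Step 3
Reactants: 6 triisopropyl[(5-methylhex-4-en-1-yn-1-yl)oxy]silane; 7 methoxyacetyl chloride
Product: 9 4-methoxy-2-(3-methylbut-2-enyl)-3-(triisopropylsilyloxy)cyclobut-2-en-1-one (racemic), via methoxyketene 8 (not isolated)
Conditions: Et3N, CH2Cl2, slow addition of 7, 0 °C → rt
Reagents that add atoms: none
Why: Dehydrochlorination keeps methoxyketene at low concentration, and the known ketene–siloxyalkyne [2+2] cycloaddition joins the nucleophilic prenyl-bearing alkyne carbon to the ketene carbonyl carbon to give the 3-siloxycyclobutenone; the new C4 centre forms without control as the racemate and is erased in step 4.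

Step 4
Reactants: 9 4-methoxy-2-(3-methylbut-2-enyl)-3-(triisopropylsilyloxy)cyclobut-2-en-1-one; 10 ethoxyacetylene
Product: 15 5-ethoxy-2-methoxy-4-(3-methylbut-2-enyl)-3-(triisopropylsilyloxy)phenol, via vinylketene 11 (not isolated), via vinylcyclobutenone 12 (not isolated), via dienylketene 13 (not isolated), via cyclohexadienone 14 (not isolated)
Conditions: 10 (3 equiv), toluene, 80 °C then 110 °C, sealed tube
Reagents that add atoms: none
Why: Thermal conrotatory four-electron opening of 9, with the C4 methoxy group turning outward, should give vinylketene 11, whose ketene C=C adds ethoxyacetylene in a [2+2] cycloaddition to vinylcyclobutenone 12; a second four-electron opening gives dienylketene 13, which closes ring A by a disrotatory six-electron electrocyclisation (C8–C8a) to cyclohexadienone 14, and enolisation gives phenol 15. The closest known reaction type is the Danheiser benzannulation of cyclobutenones with alkoxy- and siloxyacetylenes, and its first half mirrors the ketene–ynol ether cycloaddition that makes 9. Ring A is the only ring closed for good; the four-membered ring of 12 is formed by cycloaddition and reopened. No stereocentre is created, since C4 of racemic 9 and the sp3 carbon of 14 both end as the aromatic carbon C8. The step needs a single orientation of the ketene–alkyne union, and the polarisation of the ynol ether secures it: its nucleophilic unsubstituted carbon bonds to the electrophilic ketene carbon (C4a–C8a) and its oxygen-bearing carbon to the prenyl-bearing carbon (C5–C6). Because the ketene carbon becomes C8a, its oxygen is the one free hydroxyl of 15, which later fixes the direction in which ring C closes.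

Step 5
Reactants: 15 5-ethoxy-2-methoxy-4-(3-methylbut-2-enyl)-3-(triisopropylsilyloxy)phenol; 16 2,4,5-trimethoxyphenylacetic acid
Product: 18 [5-ethoxy-2-methoxy-4-(3-methylbut-2-enyl)-3-(triisopropylsilyloxy)phenyl] 2-(2,4,5-trimethoxyphenyl)acetate, via O-acylisourea 17 (not isolated)
Conditions: DCC, DMAP (cat.), CH2Cl2, 0 °C → rt
Reagents that add atoms: none
Why: Steglich esterification acylates the only free hydroxyl of 15 under neutral conditions that leave the silyl ether, the ynol-derived ethyl ether and the prenyl group untouched.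

Step 6
Reactants: 18 [5-ethoxy-2-methoxy-4-(3-methylbut-2-enyl)-3-(triisopropylsilyloxy)phenyl] 2-(2,4,5-trimethoxyphenyl)acetate
Product: 20 1-[6-ethoxy-2-hydroxy-3-methoxy-5-(3-methylbut-2-enyl)-4-(triisopropylsilyloxy)phenyl]-2-(2,4,5-trimethoxyphenyl)ethan-1-one, via titanium phenoxide 19 (not isolated)
Conditions: TiCl4, 2,6-di-tert-butylpyridine, CH2Cl2, −40 °C → rt; then H2O
Reagents that add atoms: none
Why: In this Fries rearrangement the acyl group can return only to C4a, the single unsubstituted ring carbon, which is ortho to the titanium-bound oxygen and activated by three oxygen substituents, while the hindered pyridine takes up the released proton so that the prenyl double bond and the silyl ether do not meet HCl.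

Step 7
Reactants: 20 1-[6-ethoxy-2-hydroxy-3-methoxy-5-(3-methylbut-2-enyl)-4-(triisopropylsilyloxy)phenyl]-2-(2,4,5-trimethoxyphenyl)ethan-1-one
Product: 22 5-ethoxy-8-methoxy-6-(3-methylbut-2-enyl)-7-(triisopropylsilyloxy)-3-(2,4,5-trimethoxyphenyl)chromen-4-one, via enaminone 21 (not isolated)
Conditions: Me2NCH(OMe)2, toluene, 90 °C
Reagents that add atoms: N,N-dimethylformamide dimethyl acetal, COC(OC)N(C)C
Why: The deoxybenzoin route to isoflavones applies: the active methylene condenses with the formamide acetal to an enaminone, and the C8a hydroxyl, the only free one, adds to the enamine carbon and expels dimethylamine to close ring C in one direction.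

Step 8
Reactants: 22 5-ethoxy-8-methoxy-6-(3-methylbut-2-enyl)-7-(triisopropylsilyloxy)-3-(2,4,5-trimethoxyphenyl)chromen-4-one
Product: 24 5-hydroxy-8-methoxy-6-(3-methylbut-2-enyl)-7-(triisopropylsilyloxy)-3-(2,4,5-trimethoxyphenyl)chromen-4-one, via boron chelate 23 (not isolated)
Conditions: BCl3, CH2Cl2, −78 → 0 °C; then H2O
Reagents that add atoms: none
Why: Chelation-controlled dealkylation: BCl3 bridges the C4 carbonyl and the peri C5 ether oxygen and chloride removes the ethyl group, the four methyl ethers lack such a chelating neighbour, and the C7 silyl ether keeps that oxygen from adding to the prenyl group.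

Step 9
Reactants: 24 5-hydroxy-8-methoxy-6-(3-methylbut-2-enyl)-7-(triisopropylsilyloxy)-3-(2,4,5-trimethoxyphenyl)chromen-4-one
Product: 25 6-prenylisocaviunin (5,7-dihydroxy-8-methoxy-6-(3-methylbut-2-enyl)-3-(2,4,5-trimethoxyphenyl)chromen-4-one)
Conditions: Bu4NF, AcOH, THF, 0 °C → rt
Reagents that add atoms: none
Why: Fluoride cleaves the aryl silyl ether, and buffering with acetic acid keeps the medium from opening the base-sensitive pyranone or disturbing the prenyl group.

**Compound list**

1 | prenyl bromide (1-bromo-3-methylbut-2-ene) | CC(C)=CCBr | starting material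
2 | ethynylmagnesium bromide | C#C[Mg]Br | starting material
3 | 5-methylhex-4-en-1-yne | C#CCC=C(C)C | intermediate
4 | lithium 5-methylhex-4-en-1-yn-1-ide (not isolated) | [Li]C#CCC=C(C)C | intermediate
5 | lithium 5-methylhex-4-en-1-yn-1-olate (not isolated) | [Li+].[O-]C#CCC=C(C)C | intermediate
6 | triisopropyl[(5-methylhex-4-en-1-yn-1-yl)oxy]silane | CC(C)=CCC#CO[Si](C(C)C)(C(C)C)C(C)C | intermediate
7 | methoxyacetyl chloride | COCC(=O)Cl | starting material
8 | methoxyketene (not isolated) | COC=C=O | intermediate
9 | 4-methoxy-2-(3-methylbut-2-enyl)-3-(triisopropylsilyloxy)cyclobut-2-en-1-one, racemic | COC1C(=O)C(CC=C(C)C)=C1O[Si](C(C)C)(C(C)C)C(C)C | intermediate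
10 | ethoxyacetylene | CCOC#C | starting material
11 | vinylketene, 4-methoxy-2-(3-methylbut-2-enyl)-3-(triisopropylsilyloxy)buta-1,3-dien-1-one, methoxy trans to the ketene-bearing carbon (not isolated) | O=C=C(CC=C(C)C)/C(O[Si](C(C)C)(C(C)C)C(C)C)=C/OC | intermediate
12 | vinylcyclobutenone, 3-ethoxy-4-[(Z)-2-methoxy-1-(triisopropylsilyloxy)ethenyl]-4-(3-methylbut-2-enyl)cyclobut-2-en-1-one, racemic (not isolated) | CCOC1=CC(=O)C1(CC=C(C)C)/C(O[Si](C(C)C)(C(C)C)C(C)C)=C/OC | intermediate
13 | dienylketene, 3-ethoxy-6-methoxy-4-(3-methylbut-2-enyl)-5-(triisopropylsilyloxy)hexa-1,3,5-trien-1-one, ketene arm and methoxyvinyl arm cis on the central double bond (not isolated) | O=C=C/C(OCC)=C(CC=C(C)C)\C(O[Si](C(C)C)(C(C)C)C(C)C)=C\OC | intermediate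
14 | cyclohexadienone, 3-ethoxy-6-methoxy-4-(3-methylbut-2-enyl)-5-(triisopropylsilyloxy)cyclohexa-2,4-dien-1-one, racemic (not isolated) | CCOC1=CC(=O)C(OC)C(O[Si](C(C)C)(C(C)C)C(C)C)=C1CC=C(C)C | intermediate
15 | 5-ethoxy-2-methoxy-4-(3-methylbut-2-enyl)-3-(triisopropylsilyloxy)phenol | CCOc1cc(O)c(OC)c(O[Si](C(C)C)(C(C)C)C(C)C)c1CC=C(C)C | intermediate
16 | 2,4,5-trimethoxyphenylacetic acid | COc1cc(OC)c(CC(=O)O)cc1OC | starting material
17 | O-acylisourea of 16 with DCC (not isolated) | COc1cc(OC)c(CC(=O)OC(=NC2CCCCC2)NC2CCCCC2)cc1OC | intermediate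
18 | [5-ethoxy-2-methoxy-4-(3-methylbut-2-enyl)-3-(triisopropylsilyloxy)phenyl] 2-(2,4,5-trimethoxyphenyl)acetate | CCOc1cc(OC(=O)Cc2cc(OC)c(OC)cc2OC)c(OC)c(O[Si](C(C)C)(C(C)C)C(C)C)c1CC=C(C)C | intermediate
19 | trichlorotitanium phenoxide of 20 (not isolated) | CCOc1c(C(=O)Cc2cc(OC)c(OC)cc2OC)c(O[Ti](Cl)(Cl)Cl)c(OC)c(O[Si](C(C)C)(C(C)C)C(C)C)c1CC=C(C)C | intermediate
20 | 1-[6-ethoxy-2-hydroxy-3-methoxy-5-(3-methylbut-2-enyl)-4-(triisopropylsilyloxy)phenyl]-2-(2,4,5-trimethoxyphenyl)ethan-1-one | CCOc1c(C(=O)Cc2cc(OC)c(OC)cc2OC)c(O)c(OC)c(O[Si](C(C)C)(C(C)C)C(C)C)c1CC=C(C)C | intermediate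
21 | enaminone, 3-(dimethylamino)-1-aryl-2-(2,4,5-trimethoxyphenyl)prop-2-en-1-one of 20, drawn as the E isomer, either isomer can close (not isolated) | CCOc1c(C(=O)/C(=C/N(C)C)c2cc(OC)c(OC)cc2OC)c(O)c(OC)c(O[Si](C(C)C)(C(C)C)C(C)C)c1CC=C(C)C | intermediate
22 | 5-ethoxy-8-methoxy-6-(3-methylbut-2-enyl)-7-(triisopropylsilyloxy)-3-(2,4,5-trimethoxyphenyl)chromen-4-one | CCOc1c(CC=C(C)C)c(O[Si](C(C)C)(C(C)C)C(C)C)c(OC)c2occ(-c3cc(OC)c(OC)cc3OC)c(=O)c12 | intermediate
23 | C5–O dichloroboron chelate of 24 (not isolated) | COc1cc(OC)c(-c2coc3c(OC)c(O[Si](C(C)C)(C(C)C)C(C)C)c(CC=C(C)C)c(OB(Cl)Cl)c3c2=O)cc1OC | intermediate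
24 | 5-hydroxy-8-methoxy-6-(3-methylbut-2-enyl)-7-(triisopropylsilyloxy)-3-(2,4,5-trimethoxyphenyl)chromen-4-one | COc1cc(OC)c(-c2coc3c(OC)c(O[Si](C(C)C)(C(C)C)C(C)C)c(CC=C(C)C)c(O)c3c2=O)cc1OC | intermediate
25 | 6-prenylisocaviunin | COc1cc(OC)c(-c2coc3c(OC)c(O)c(CC=C(C)C)c(O)c3c2=O)cc1OC | target

**Step count**

Total step count: 9. Longest linear sequence: 9 steps (1 → 3 → 6 → 9 → 15 → 18 → 20 → 22 → 24 → 25).

**Steps most likely to fail**

Step 4 (benzannulation). The doubly oxygenated cyclobutenone may release vinylketene 11 only slowly. The ketene may then be used up by self-condensation or by acylating phenol 15 already formed, while the volatile ynol ether is lost or polymerises. The fallback sets out again from 9 and traps the vinylketene with the more nucleophilic, less volatile 1,1-diethoxyethene (toluene, 80 °C). This ketene–ketene acetal [2+2] addition should give 3,3-diethoxy-2-[(Z)-2-methoxy-1-(triisopropylsilyloxy)ethenyl]-2-(3-methylbut-2-enyl)cyclobutan-1-one F1. Elimination of ethanol from F1 (Et3N or further heating) gives vinylcyclobutenone 12, where the fallback rejoins the route, and 12 goes on to 15 as in step 4.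

Step 6 (Fries rearrangement). The Lewis acid may attack the prenyl double bond, strip the ethyl or silyl ether by chelation once the ketone is formed, or the arylacetyl cation may lose carbon monoxide. The fallback makes C4a the nucleophile. From 15, bromination at the only free ring carbon (NBS, CH2Cl2, −78 °C) should give 2-bromo-3-ethoxy-6-methoxy-4-(3-methylbut-2-enyl)-5-(triisopropylsilyloxy)phenol F2. Acid 16 is converted (DCC, MeNHOMe·HCl, Et3N) into N-methoxy-N-methyl-2-(2,4,5-trimethoxyphenyl)acetamide F3. Treating F2 with n-BuLi (2.1 equiv, THF, −78 °C; O-deprotonation, then bromine–lithium exchange) and then with F3 should give deoxybenzoin 20 after work-up, where the route is rejoined.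

Step 8 (de-ethylation at C5). Under the Lewis acid, HCl may add to the prenyl double bond or an oxygen may cyclise onto it, the C7 silyl group may be lost before the ethyl group, or the ethyl ether may cleave too slowly. The fallback changes both order and mechanism. From 22, Bu4NF/AcOH should give 5-ethoxy-7-hydroxy-8-methoxy-6-(3-methylbut-2-enyl)-3-(2,4,5-trimethoxyphenyl)chromen-4-one F4. Nucleophilic de-ethylation of F4 with LiCl in DMF at 130–150 °C (chloride attacks the ethyl group of the only ether ortho to the carbonyl, with no acid present) should then give target 25 directly.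

**Further compounds**

F1 | step 4 | 3,3-diethoxy-2-[(Z)-2-methoxy-1-(triisopropylsilyloxy)ethenyl]-2-(3-methylbut-2-enyl)cyclobutan-1-one (racemic) | CCOC1(OCC)CC(=O)C1(CC=C(C)C)/C(O[Si](C(C)C)(C(C)C)C(C)C)=C/OC
F2 | step 6 | 2-bromo-3-ethoxy-6-methoxy-4-(3-methylbut-2-enyl)-5-(triisopropylsilyloxy)phenol | CCOc1c(Br)c(O)c(OC)c(O[Si](C(C)C)(C(C)C)C(C)C)c1CC=C(C)C
F3 | step 6 | N-methoxy-N-methyl-2-(2,4,5-trimethoxyphenyl)acetamide | COc1cc(OC)c(CC(=O)N(C)OC)cc1OC
F4 | step 8 | 5-ethoxy-7-hydroxy-8-methoxy-6-(3-methylbut-2-enyl)-3-(2,4,5-trimethoxyphenyl)chromen-4-one | CCOc1c(CC=C(C)C)c(O)c(OC)c2occ(-c3cc(OC)c(OC)cc3OC)c(=O)c12
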